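**Retrosynthetic overview**
1. Target ⇒ global deprotection of a bis-TBS ether/acetonide ⇐ trans-2,3-dihydrobenzofuran closed last by an intramolecular Mitsunobu etherification of an o-hydroxyaryl allylic carbinol (inversion at C2).
2. Carbinol ⇐ Nozaki–Hiyama–Kishi (NHK) coupling of an α-aryl-β-silyloxy aldehyde with a cis-diol cyclohexenyl iodide.
3. The aldehyde and its C3 stereocentre ⇐ aromatic Claisen rearrangement (the key sigmatropic C3a–C3 bond formation, with chirality transfer) of an aryl ether of an (R)-allylic alcohol. The phenol comes from eugenol.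
4. The cyclohexenyl iodide ⇐ (−)-quinic acid, which supplies the cis-diol of the correct absolute configuration.
5. Order of ring formation: benzene (from eugenol) → C3a–C3 bond (Claisen) → cyclohexene (chiral pool) → furan ring (Mitsunobu C2–O closure).

Assumption: (R)-but-3-en-2-ol, (−)-quinic acid, eugenol and allyl TBS ether are purchased. The minor NHK diastereomer is removed by chromatography.

---

**Step 1**
Reactants: 1, eugenol (4-allyl-2-methoxyphenol)
Product: 2, 4-(3-hydroxypropyl)-2-methoxyphenol
Conditions: 9-BBN (2.2 equiv), THF, 0 °C→rt; then NaOH (aq), H2O2, 0 °C→rt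
Reagents that add atoms: hydrogen peroxide, OO (supplies the OH oxygen)
Why: Anti-Markovnikov hydroboration–oxidation converts the terminal alkene to the primary alcohol; the extra borane equivalent covers the phenol O–H.

**Step 2**
Reactants: 2
Product: 3, 4-[3-(TBSO)propyl]-2-methoxyphenol (phenol free)
Conditions: TBSCl (1.05 equiv), imidazole, CH2Cl2, 0 °C
Reagents that add atoms: TBSCl, CC(C)(C)[Si](C)(C)Cl
Why: The primary alcohol silylates faster than the hindered, less nucleophilic phenol. The primary OH must be masked before the Mitsunobu step.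

**Step 3**
Reactants: 4, (R)-but-3-en-2-ol; 5, allyl tert-butyldimethylsilyl ether (3 equiv)
Product: 6, (2R,3E)-5-(TBSO)pent-3-en-2-ol
Conditions: Grubbs II (5 mol %), CH2Cl2, 40 °C
Reagents that add atoms: none (5 is a reactant; ethylene is lost)
Why: Cross-metathesis gives the E-1,2-disubstituted alkene and leaves the carbinol stereocentre, the sole chirality source for C3, untouched.

**Step 4**
Reactants: 3; 6
Product: 7, aryl (2S,3E)-5-(TBSO)pent-3-en-2-yl ether of 3
Conditions: PPh3, DIAD, THF, 0 °C→rt
Reagents that add atoms: none (PPh3/DIAD leave as Ph3P=O and the hydrazide)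
Why: Mitsunobu O-arylation is an SN2 displacement with clean inversion, so the (R)-alcohol gives the (S)-ether needed for the (R)-configured benzylic carbon after the Claisen.

**Step 5**
Reactants: 7
Product: 8, 2-methoxy-4-[3-(TBSO)propyl]-6-[(1R,2E)-1-(TBSOCH2)but-2-en-1-yl]phenol
Conditions: o-dichlorobenzene, 190 °C, sealed tube/µW, 2 h
Reagents that add atoms: none
Why: In the aromatic Claisen [3,3] shift the chair transition state has the E-substituent and the methyl group pseudo-equatorial, and the shift is suprafacial, so the (S)-ether stereocentre becomes the (R) C3 stereocentre. The free ortho position is the only site open (the other ortho position carries OMe).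

**Step 6**
Reactants: 8
Product: 9, (2R)-2-[2-hydroxy-3-methoxy-5-(3-TBSO-propyl)phenyl]-3-(TBSO)propanal, which exists as its 2-hydroxy-2,3-dihydrobenzofuran lactol
Conditions: O3, CH2Cl2/MeOH, −78 °C (1 equiv, pyridine traces); then Me2S
Reagents that add atoms: ozone, [O-][O+]=O (supplies the aldehyde oxygen)
Why: Ozonolysis cleaves the disubstituted alkene and leaves C2 at the aldehyde oxidation level. Cyclic hemiacetal formation with the ortho-phenol protects the epimerizable α-aryl centre.

**Step 7**
Reactants: 10, (−)-quinic acid ((1S,3R,4S,5R)-1,3,4,5-tetrahydroxycyclohexane-1-carboxylic acid)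
Product: 11, 3,4-O-isopropylidene-quinide (1,5-lactone, cis-3,4-diol as acetonide)
Conditions: Me2C(OMe)2, TsOH·H2O (cat.), acetone, rt
Reagents that add atoms: 2,2-dimethoxypropane, COC(C)(C)OC (supplies the CMe2 unit)
Why: Acetal formation takes the cis-3,4-diol selectively (the 4,5-trans diol cannot), and the acid cis to the 5-OH closes to the lactone. All pool stereocentres are retained.

**Step 8**
Reactants: 11
Product: 12, 3,4-O-isopropylidene-quinic acid
Conditions: LiOH·H2O, THF/H2O, rt; then KHSO4 to pH ≈ 3
Reagents that add atoms: water, O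
Why: Saponification opens the lactone under conditions the acetonide tolerates. The free α-hydroxy acid is needed for oxidative decarboxylation.

**Step 9**
Reactants: 12
Product: 13, 3,4-O-isopropylidene-5-hydroxycyclohexanone (quinic-derived; stereochemistry as in list)
Conditions: Pb(OAc)4, pyridine, CH2Cl2, 0 °C→rt
Reagents that add atoms: none
Why: Pb(OAc)4 oxidative decarboxylation converts the tertiary α-hydroxy acid to the ketone with loss of CO2 and no change at C3–C5.

**Step 10**
Reactants: 13
Product: 14, (4S,5R)-4,5-(isopropylidenedioxy)cyclohex-2-en-1-one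
Conditions: MsCl, Et3N, CH2Cl2, 0 °C; then DBU, rt
Reagents that add atoms: none (the mesylate leaves)
Why: E1cB elimination of the β-mesyloxy ketone gives the conjugated enone. Its 4,5-cis-diol stereochemistry is that of the target ring.

**Step 11**
Reactants: 14
Product: 15, (4S,5R)-2-iodo-4,5-(isopropylidenedioxy)cyclohex-2-en-1-one
Conditions: I2, pyridine/CH2Cl2 (1:1), 0 °C→rt
Reagents that add atoms: iodine, II
Why: α-Iodination of the enone (pyridine Michael addition–iodination–elimination) installs iodine at the carbon that becomes C1′.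

**Step 12**
Reactants: 15
Product: 16, 2-iodo-4,5-(isopropylidenedioxy)cyclohex-2-en-1-ol (mixture of carbinol epimers)
Conditions: NaBH4, CeCl3·7H2O, MeOH, −20 °C
Reagents that add atoms: none (hydride H only)
Why: Luche 1,2-reduction gives the allylic alcohol without touching C–I or the alkene. The new carbinol centre is removed in the next step.

**Step 13**
Reactants: 16
Product: 17, (3S,4R)-1-iodo-3,4-(isopropylidenedioxy)cyclohex-1-ene
Conditions: MsCl, Et3N, CH2Cl2, −30 °C; then LiEt3BH, THF, 0 °C
Reagents that add atoms: none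
Why: SN2 hydride displacement of the unisolated allylic mesylate replaces C–O by C–H. Both carbinol epimers converge on 17, and C3′/C4′ are not involved.

**Step 14**
Reactants: 9; 17
Product: 18, the open-chain (2R,3R) carbinol: 2-[(R)-1-(TBSOCH2)-2-hydroxy-2-(cyclohexenyl)ethyl]-phenol, diol as acetonide
Conditions: CrCl2 (6 equiv), NiCl2 (5 mol %), DMF, rt
Reagents that add atoms: none
Why: The NHK reaction couples the vinyl iodide under neutral, non-enolising conditions that protect the α-stereocentre. Felkin–Anh addition anti to the large aryl group sets the carbinol (2R); the minor epimer is separated chromatographically.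

**Step 15**
Reactants: 18
Product: 19, protected (2S,3R)-trans-2,3-dihydrobenzofuran
Conditions: PPh3, DIAD, THF, 0 °C→rt
Reagents that add atoms: none
Why: Intramolecular Mitsunobu etherification is a 5-exo SN2 by the phenol with inversion at C2. The (2R) carbinol becomes (2S), trans to the (3R) centre.

**Step 16**
Reactants: 19
Product: 20, target
Conditions: TsOH·H2O (0.3 equiv), MeOH, rt
Reagents that add atoms: none
Why: Acid-catalysed methanolysis removes both primary TBS ethers and transketalizes the acetonide to release the cis-diol. No stereocentre is touched.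

---

**Compound list**

| # | Name | SMILES | Role |
|---|---|---|---|
| 1 | eugenol | C=CCc1ccc(O)c(OC)c1 | starting material |
| 2 | 4-(3-hydroxypropyl)-2-methoxyphenol | OCCCc1ccc(O)c(OC)c1 | intermediate |
| 3 | 4-[3-(TBSO)propyl]-2-methoxyphenol | CC(C)(C)[Si](C)(C)OCCCc1ccc(O)c(OC)c1 | intermediate |
| 4 | (R)-but-3-en-2-ol | C=C[C@@H](C)O | starting material |
| 5 | allyl TBS ether | C=CCO[Si](C)(C)C(C)(C)C | starting material |
| 6 | (2R,3E)-5-(TBSO)pent-3-en-2-ol | C[C@@H](O)/C=C/CO[Si](C)(C)C(C)(C)C | intermediate |
| 7 | aryl (S)-allyl ether | CC(C)(C)[Si](C)(C)OCCCc1ccc(O[C@@H](C)/C=C/CO[Si](C)(C)C(C)(C)C)c(OC)c1 | intermediate |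
| 8 | Claisen phenol (R) | CC(C)(C)[Si](C)(C)OCCCc1cc(OC)c(O)c([C@H](CO[Si](C)(C)C(C)(C)C)/C=C/C)c1 | intermediate |
| 9 | (2R)-aryl aldehyde (lactol form) | CC(C)(C)[Si](C)(C)OCCCc1cc(OC)c(O)c([C@@H](C=O)CO[Si](C)(C)C(C)(C)C)c1 | intermediate |
| 10 | (−)-quinic acid | C1[C@H]([C@@H]([C@@H](C[C@]1(C(=O)O)O)O)O)O | starting material |
| 11 | 3,4-O-isopropylidene-quinide | O=C1O[C@@H]2C[C@@]1(O)C[C@H]3OC(C)(C)O[C@@H]23 | intermediate |
| 12 | 3,4-O-isopropylidene-quinic acid | OC(=O)[C@]1(O)C[C@H]2OC(C)(C)O[C@H]2[C@H](O)C1 | intermediate |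
| 13 | 5-hydroxy-3,4-acetonide cyclohexanone | O=C1C[C@H]2OC(C)(C)O[C@H]2[C@H](O)C1 | intermediate |
| 14 | (4S,5R)-acetonide enone | O=C1C=C[C@@H]2OC(C)(C)O[C@@H]2C1 | intermediate |
| 15 | 2-iodoenone | O=C1C(I)=C[C@@H]2OC(C)(C)O[C@@H]2C1 | intermediate |
| 16 | 2-iodo allylic alcohol (carbinol epimers) | OC1C(I)=C[C@@H]2OC(C)(C)O[C@@H]2C1 | intermediate |
| 17 | (3S,4R)-1-iodo-3,4-acetonide-cyclohexene | IC1=C[C@@H]2OC(C)(C)O[C@@H]2CC1 | intermediate |
| 18 | NHK carbinol (2R,3R) | CC(C)(C)[Si](C)(C)OCCCc1cc(OC)c(O)c([C@H](CO[Si](C)(C)C(C)(C)C)[C@@H](O)C2=C[C@@H]3OC(C)(C)O[C@@H]3CC2)c1 | intermediate |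
| 19 | protected trans-dihydrobenzofuran | COc1cc(CCCO[Si](C)(C)C(C)(C)C)cc2c1O[C@H](C1=C[C@@H]3OC(C)(C)O[C@@H]3CC1)[C@H]2CO[Si](C)(C)C(C)(C)C | intermediate |
| 20 | target | COc1cc(CCCO)cc2c1O[C@H](C1=C[C@H](O)[C@H](O)CC1)[C@H]2CO | target |

**Total steps:** 16
**Longest linear sequence:** 10 steps (from (−)-quinic acid: steps 7–16)

**Three steps most likely to fail**
1. **Step 13, allylic mesylate reduction.** SN2′ or E2 may compete with SN2 hydride delivery and give the wrong alkene position. Fallback: radical Barton–McCombie deoxygenation of 16 (thiocarbonylimidazolide, (TMS)3SiH, Et3B/O2, low temperature) instead of ionic displacement.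
2. **Step 14, NHK coupling.** A hindered, epimerizable α-aryl aldehyde may give poor diastereoselectivity or partial racemization at C3. Fallback: convert lactol 9 to its acetate and add the cyclohexenyl nucleophile (alkenyl trifluoroborate or zinc) to the Lewis-acid-generated oxocarbenium ion. This should give trans-2,3 directly and remove the need for Step 15.
3. **Step 15, Mitsunobu ring closure.** Only the (2R) carbinol gives the trans product, and SN2′ or elimination may intervene.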